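The constant I carry is the take, which is the Z lost per G charged, read at the last reading of a run. The zeta run gives 0.988 and the beta run 0.986. So I use the take, their mean, 0.987. I treat G as the limiting reagent in both new flasks, with less charged than Z .

| flask | Z | G | remark | time |
|---|---|---|---|---|
| zeta | 2 M | 0.86 M | run made earlier |  |
| beta | 2 M | 0.98 M | run made earlier |  |
| ash | 2.0 M | 1.00 M |  | 3.0 h |
| birch | 2.0 M | 1.50 M |  | 3.0 h |

| run | time / min | L / % | Z / % | D / % | X / % |
|---|---|---|---|---|---|
| zeta | 20.0 | 3.0 | 92.7 | 2.5 | 5.3 |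
| zeta | 40.0 | 5.3 | 78.8 | 4.0 | 9.6 |
| zeta | 50.0 | 8.5 | 73.7 | 8.5 | 11.0 |
| zeta | 80.0 | 11.3 | 60.8 | 14.7 | 11.4 |
| zeta | 90.0 | 9.9 | 58.8 | 16.0 | 13.0 |
| zeta | 120 | 10.1 | 57.5 | 18.0 | 10.0 |
| beta | 6.00 | 0 | 97.8 | 0.9 | 0.8 |
| beta | 20.0 | 0.4 | 90.6 | 0.8 | 5.4 |
| beta | 40.0 | 7.1 | 79.5 | 3.6 | 10.6 |
| beta | 50.0 | 7.9 | 72.0 | 6.7 | 11.9 |
| beta | 80.0 | 11.2 | 56.5 | 12.1 | 13.7 |
| beta | 90.0 | 12.6 | 54.6 | 18.2 | 14.2 |
| beta | 120 | 12.2 | 51.7 | 20.0 | 11.4 |

(each reading ± 1 percentage point)

- as a solid, counted per litre of solution: G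
- at the start none of G is in solution
- a reading of L is of its free form alone

- which of these there is most of at the end, counted by the Z in it, ash (X / D / Z / L)
- which of these there is most of at the end, counted by the Z in it, birch (X / D / Z / L)
- how much there is at the end of the one of these that leads, in percent of the Z charged: ash
- how much there is at the end of the one of these that leads, in percent of the Z charged: birch

My ledger follows each mole of G, as the mean of the same two last readings. D holds 0.413 of Z. L holds 0.242 and X holds 0.233. The books close with an unseen entry of 0.0991.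

Is there time? At the pace of the beta run up to 80.0 min, birch needs 136 min to lose its share of Z, which is less than the time allowed.

So I reckon ash at Z 50.6% and D 20.7%, and Z leads. I reckon birch at Z 26.0% and D 31.0%, and D leads.

The forecast names the same leaders: Z at 50% in ash and D at 40% in birch. For birch it differs from my D: “D takes about 60% of the flux, so D reaches about 40%, above Z.”

Ash ends with Z leading at 50.1%. Birch ends with D leading at 34.2%, which is 5.8 percentage points below the forecast and 3.2 points above my reckoning.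

    Z + Q → X + J (k = 6.80 × 10⁻⁴ M⁻¹ s⁻¹)
    X ⇌ L (K = 1.00, k = 0.00110 s⁻¹)
    X ⇌ D (K = 2.30, k = 5.00 × 10⁻⁴ s⁻¹)
    G ⇌ Q, rate k4*(cs4 - [Q]) while solid is left; crystals form when [Q] > cs4 (solubility = 0.650 M, k = 5.10 × 10⁻⁴ s⁻¹)
    L ⇌ E (K = 0.160, k = 1.70 × 10⁻⁴ s⁻¹)

The take gave birch Z 26.0%, and the flask holds 27.4%. Now I charge ash with 1.7 M of G instead. The take gives Z 16.1% and the ledger gives D 35.1%. That flask ends with D leading at 36.6% and Z at 20.8%. There, Q, the dissolved G, still stands at 0.116 M after 3.00 h. Applied to the G charged minus that Q, the take gives Z 21.8%, against the 20.8% in that flask.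

The earlier runs and the new flask stem from a simulated flask with made-up constants; noise was put on by code.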